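(The earlier runs and the new flask are simulated for substances that don't exist; noise was put on by code.)

The trap in the winter flask is its charge: 1.1 equiv of partner reads as an excess, yet the product levels off at a third of the substrate charged.

| flask | substrate | partner | initiator | remark | time |
|---|---|---|---|---|---|
| winter | 0.050 M | 1.1 equiv | 5 mol% | the very flask that is asked about, followed so far |  |
| flask | 0.050 M | 1.10 equiv | 5 mol% |  | 2.5 d |

winter run (percent of the substrate charged)

| time / h | substrate / % | product / % |
|---|---|---|
| 1.50 | 90.8 | 9.1 |
| 5.00 | 77.5 | 21.9 |
| 8.00 | 71.6 | 27.7 |
| 12.0 | 69.0 | 31.1 |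
| 20.0 | 66.6 | 32.7 |
| 25.0 | 66.6 | 33.0 |
| 30.0 | 66.5 | 33.1 |

(readings scatter by 0.3 percentage points)

- what was read earlier has a scatter of 0.3 percentage points, one standard deviation

- part of the substrate gone at 2.5 d
- the product standing at 2.5 d, as a percentage of the substrate charged

The last product reading over the charge gives 30.1%; this is the partner yield, the product standing per partner charged. If the plateau marks the end of the partner's supply, product is this yield times the equivalents, so 1.10 equiv gives 33.1% at 2.5 d.

One number is not enough, because it carries no clock. The substrate's gap to its plateau falls from 11 percentage points at 5.00 h to 2.5 points at 12.0 h, a half-time of 3.27 h, and 2.5 d lies far beyond that. Nor does it cover the substrate: at 30.0 h the balance lacks 0.4 points, close to the scatter of 0.3 points. So we commit to 33.5% of the substrate gone.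

The forecast gives 33.6% gone and 33.2% of product, expecting little change “since no fresh initiator is added”.

The flask gives 34.1% gone and 33.4% of product, a partner yield of 30.4%.

    2 second chain carrier → ended chains A (k = 4.20 × 10⁶ M⁻¹ s⁻¹)
    2 first chain carrier → ended chains B (k = 2.00 × 10⁸ M⁻¹ s⁻¹)
    partner → decomposed reagent (k = 0.150 h⁻¹)
    partner + first chain carrier → product + second chain carrier (k = 3.04 × 10⁷ M⁻¹ h⁻¹)
    substrate + second chain carrier → by-product + first chain carrier (k = 28500 M⁻¹ s⁻¹)
    initiator → 2 initiating radical (k = 0.00134 h⁻¹)
    substrate + initiating radical → capped initiator + first chain carrier (k = 1.69 × 10⁵ M⁻¹ s⁻¹)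

Partner is this flask's limiting reagent, with 0% left at 2.50 d against 66% of the substrate. In this flask more of the partner ended as decomposed reagent, 0.0383 M, than as product, 0.0167 M, and the run without the pairing of first chain carrier into ended chains B reaches 100% conversion, against 34.1% with it. For the neighbour charged with 2.80 equiv of partner, the partner yield gives 84.3% of product, and that neighbour stands at 84.7%.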